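**Retrosynthetic overview**
- The ester C–O bond is not the last bond made. The final disconnection is the unactivated C(sp3)–C(sp3) bond between C16 and C17 of the side chain, formed by a room-temperature alkyl–alkyl Suzuki–Miyaura coupling on the unprotected catechol ester.
- This splits the iso-C22 chain into a C16 ω-bromoalkyl 2,3-dihydroxybenzoate and a C6 iso-branched alkylborane made in the flask from a cheap volatile alkene.
- The bromo ester goes back to free 2,3-dihydroxybenzoic acid and a C16 bromo alcohol (carboxyl-selective Mitsunobu reaction), and the bromo alcohol to a symmetric C16 diol.
- No ring is formed: the only ring, the catechol benzene ring, is bought. No protecting group is used.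

Assumption: the target has no stereocentre (it is achiral), so "single enantiomer" sets no stereochemical task and no step has to control configuration.

**Step 1**
Reactants: 1 hexadecane-1,16-diol
Product: 2 16-bromohexadecan-1-ol
Conditions: 48% aq HBr (1.2 equiv), toluene, reflux, 36 h
Reagents that add atoms: hydrogen bromide, Br
Why: Acid-mediated SN2 substitution of a primary alcohol (HBr monobromination of an α,ω-diol); in the two-phase toluene/aqueous HBr system the first-formed bromo alcohol moves into toluene as hydrogen-bonded aggregates that shield its remaining OH, so the monobromide forms selectively, and no stereocentre is involved.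

**Step 2**
Reactants: 2 16-bromohexadecan-1-ol; 3 2,3-dihydroxybenzoic acid
Product: 4 16-bromohexadecyl 2,3-dihydroxybenzoate
Conditions: 3 (1.2 equiv), PPh3 (1.3 equiv), DIAD (1.3 equiv), THF, 0 °C to rt, 12 h
Reagents that add atoms: none
Why: Mitsunobu esterification; the alcohol is activated as its alkoxyphosphonium ion and displaced in an SN2 step by the carboxylate, the only group acidic enough to be ionised by the betaine (pKa about 3 against 9 or more for the phenols, one of which is hydrogen-bonded to the carbonyl), so the free catechol needs no protection, the primary bromide is untouched at room temperature, and no stereocentre is involved.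

**Step 3**
Reactants: 4 16-bromohexadecyl 2,3-dihydroxybenzoate; 5 4-methylpent-1-ene; 6 9-borabicyclo[3.3.1]nonane (9-BBN, 0.5 M in THF)
Product: 8 gentiside A (20-methylhenicosyl 2,3-dihydroxybenzoate), via B-(4-methylpentyl)-9-BBN 7 (not isolated)
Conditions: 5 (2.2 equiv), 6 (2.0 equiv), THF, 0 °C to rt, 4 h; then 4 (1.0 equiv), Pd(OAc)2 (5 mol %), PCy3 (10 mol %), K3PO4·H2O (3.5 equiv), degassed THF, Ar, rt, 24 h
Reagents that add atoms: none
Why: Anti-Markovnikov hydroboration of the terminal alkene followed by a B-alkyl Suzuki–Miyaura alkyl–alkyl cross-coupling; the bulky, electron-rich PCy3 complex of zerovalent palladium adds to the primary C–Br bond by an SN2-type path at room temperature and transmetallation from the base-activated alkylborane outruns β-hydride elimination, while the trialkylborane is not protonated by phenols, the hydrated phosphate in THF is too weak and insoluble to drive O-alkylation of the catechol, the aryl ester is inert, and no stereocentre is formed (tolerance of the free catechol under these conditions is the untested element).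

**Compound list**
1 | hexadecane-1,16-diol | OCCCCCCCCCCCCCCCCO | starting material
2 | 16-bromohexadecan-1-ol | OCCCCCCCCCCCCCCCCBr | intermediate
3 | 2,3-dihydroxybenzoic acid | OC(=O)c1cccc(O)c1O | starting material
4 | 16-bromohexadecyl 2,3-dihydroxybenzoate | BrCCCCCCCCCCCCCCCCOC(=O)c1cccc(O)c1O | intermediate
5 | 4-methylpent-1-ene | C=CCC(C)C | starting material
6 | 9-borabicyclo[3.3.1]nonane (9-BBN, drawn as the monomer) | B1C2CCCC1CCC2 | starting material
7 | 9-(4-methylpentyl)-9-borabicyclo[3.3.1]nonane (B-(4-methylpentyl)-9-BBN, not isolated) | CC(C)CCCB1C2CCCC1CCC2 | intermediate
8 | gentiside A, 20-methylhenicosyl 2,3-dihydroxybenzoate (achiral) | CC(C)CCCCCCCCCCCCCCCCCCCOC(=O)c1cccc(O)c1O | target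

**Totals**
Total step count: 3. Longest linear sequence: 3 steps (1 to 2 to 4 to 8).

**Steps most likely to fail, with fallbacks**

Step 3 (highest risk): the alkyl–alkyl coupling has to run in the presence of an unprotected catechol. Catecholate could bind boron or palladium, 4 could slowly O-alkylate itself, and β-hydride elimination could give the terminal alkene. The fallback inverts the order of events to the ester-last sequence, so the palladium step never sees the catechol. It sets out from 2. Bromo alcohol 2 is coupled with alkylborane 7 (made from 5 and 6 as in step 3) using Pd(OAc)2, PCy3 and K3PO4·H2O in THF at rt to give 20-methylhenicosan-1-ol F3. F3 is then esterified with 3 by the carboxyl-selective Mitsunobu reaction (PPh3, DIAD, THF, 0 °C to rt). The fallback comes back to the route at 8.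

Step 2: the hydroxy acid is intramolecularly hydrogen-bonded and may react sluggishly, and some phenol O-alkylation is possible. The fallback replaces SN2 activation of the alcohol by acylation through a photogenerated quinoketene. It sets out from 3. Acid 3 is condensed with acetone (TFAA, TFA, 0 °C to rt) to give 8-hydroxy-2,2-dimethyl-4H-1,3-benzodioxin-4-one F2. Irradiation of F2 (300 nm, CH2Cl2, rt) with 2 (1.5 equiv) expels acetone, and the quinoketene is trapped by the primary alcohol under neutral conditions; the alkyl bromide does not absorb at this wavelength. The fallback comes back to the route at 4.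

Step 1: monobromination of a waxy C16 diol may give diol/monobromide/dibromide mixtures that are hard to separate. The fallback moves the desymmetrisation off the diol and avoids both compound 2 and the Mitsunobu step. It sets out from 1. Diol 1 is brominated exhaustively (48% aq HBr, conc. H2SO4, reflux) to 1,16-dibromohexadecane F1. F1 is used in threefold excess to alkylate the carboxylate of 3 (KHCO3, DMF, 45 °C); bicarbonate ionises only the CO2H, so the phenols are not alkylated. The non-polar excess F1 is recovered by a hexane wash and reused. The fallback comes back to the route at 4.

**Further compounds**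
F1 | step 1 | 1,16-dibromohexadecane | BrCCCCCCCCCCCCCCCCBr
F2 | step 2 | 8-hydroxy-2,2-dimethyl-4H-1,3-benzodioxin-4-one | CC1(C)OC(=O)c2cccc(O)c2O1
F3 | step 3 | 20-methylhenicosan-1-ol | CC(C)CCCCCCCCCCCCCCCCCCCO
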